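**Retrosynthetic overview**
1. Last C–C bond: C4 (upper unit)–C8 (middle unit), by Friedel–Crafts capture of the flavan-4-yl cation derived from (S)-liquiritigenin by the middle–lower dimer; then deacetylation and hydrogenolysis.
2. Key disconnection: ring C of the middle unit is closed at C2–C3. An O-aryl oxocarbenium ion (O1=C2, from the ring A phenol oxygen and the 4-benzyloxybenzaldehyde carbon) is attacked by C3 of an ortho (E)-enol acetate (C3=C4); the C4 cation left behind is captured in the same flask by C8 of protected (−)-epiafzelechin, which makes the C4–C8 interflavan bond.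
3. Enabling feature: C4 of the middle ring C is benzylic to the phloroglucinol-type ring A (donors O1 on C8a, O5 and O7) and C3 carries oxygen. A C3=C4 styrenyl enol ester is therefore nucleophilic at C3, the cation at C4 is the well-stabilised flavan-4-yl cation, and the 3-acyloxy group steers the incoming arene to the β face.
4. The cyclisation precursor comes from 2,4,6-trihydroxybenzaldehyde (ring A and C4), a diborylmethane (C3) and 4-benzyloxybenzaldehyde (C2 and ring B).
5. Ring order: lower-unit rings from the chiral pool; middle ring C in the key step; upper-unit rings from the chiral pool, attached last.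

Key step: step 9

Remark: (−)-epiafzelechin and (S)-liquiritigenin are taken as purchasable, enantiopure natural products.
Remark: in step 9 whichever enantiomer of the chiral acid favours the (2R,3R) series is used.

Step 1
Reactants: 1 (−)-epiafzelechin
Product: 2 5,7,4′-tri-O-benzyl-(−)-epiafzelechin
Conditions: BnBr (3.3 equiv), K2CO3, DMF, 0 °C → rt
Reagents that add atoms: benzyl bromide, BrCc1ccccc1
Why: Williamson ether synthesis; carbonate deprotonates only the three phenols, so the secondary 3-OH should stay free and no stereocentre is touched.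

Step 2
Reactants: 2 5,7,4′-tri-O-benzyl-(−)-epiafzelechin
Product: 3 3-O-acetyl-5,7,4′-tri-O-benzyl-(−)-epiafzelechin
Conditions: Ac2O, pyridine, DMAP (cat.), CH2Cl2, rt
Reagents that add atoms: acetic anhydride, CC(=O)OC(C)=O
Why: DMAP-catalysed acylation of the secondary alcohol removes the last O–H, so that in step 9 only ring A carbon C8 can act as the nucleophile.

Step 3
Reactants: 4 2,4,6-trihydroxybenzaldehyde
Product: 5 2,4-bis(benzyloxy)-6-hydroxybenzaldehyde
Conditions: BnBr (2.05 equiv), K2CO3 (2.1 equiv), DMF, rt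
Reagents that add atoms: benzyl bromide, BrCc1ccccc1
Why: Williamson ether synthesis; the 4-OH and one ortho OH are alkylated, while the remaining ortho OH is hydrogen-bonded to the formyl group, is the least nucleophilic and should stay free.

Step 4
Reactants: 5 2,4-bis(benzyloxy)-6-hydroxybenzaldehyde
Product: 6 2,4-bis(benzyloxy)-6-(triisopropylsilyloxy)benzaldehyde
Conditions: i-Pr3SiCl, imidazole, DMAP (cat.), DMF, rt
Reagents that add atoms: triisopropylsilyl chloride, CC(C)[Si](Cl)(C(C)C)C(C)C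
Why: silylation masks the only acidic proton before the carbanion chemistry of step 5 and the copper-mediated C–O coupling of step 6, and the bulky silyl group is slow to migrate.

Step 5
Reactants: 6 2,4-bis(benzyloxy)-6-(triisopropylsilyloxy)benzaldehyde; 7 bis(4,4,5,5-tetramethyl-1,3,2-dioxaborolan-2-yl)methane
Product: 9 (E)-2-[2,4-bis(benzyloxy)-6-(triisopropylsilyloxy)styryl]-4,4,5,5-tetramethyl-1,3,2-dioxaborolane, via lithio-bis(pinacolboryl)methane 8 (not isolated)
Conditions: 7, lithium 2,2,6,6-tetramethylpiperidide (LiTMP), THF, 0 °C; then 6, −78 °C → rt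
Reagents that add atoms: none
Why: boron–Wittig olefination; the α-boryl carbanion adds to the aldehyde and syn B–O elimination should deliver the trans alkenylboronate, which fixes the E geometry needed in step 9.

Step 6
Reactants: 9 (E)-2-[2,4-bis(benzyloxy)-6-(triisopropylsilyloxy)styryl]-4,4,5,5-tetramethyl-1,3,2-dioxaborolane
Product: 10 (E)-2-[2,4-bis(benzyloxy)-6-(triisopropylsilyloxy)phenyl]vinyl acetate
Conditions: Cu(OAc)2 (2 equiv), Et3N (3 equiv), 4 Å MS, MeCN, air, rt → 40 °C
Reagents that add atoms: copper diacetate, CC(=O)[O-].CC(=O)[O-].[Cu+2]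
Why: Chan–Lam-type copper-mediated C–O coupling of an alkenylboron compound with carboxylate; transmetalation to divalent copper and C–O reductive elimination proceed with retention, so the E enol acetate should result.

Step 7
Reactants: 10 (E)-2-[2,4-bis(benzyloxy)-6-(triisopropylsilyloxy)phenyl]vinyl acetate
Product: 11 (E)-2-[2,4-bis(benzyloxy)-6-hydroxyphenyl]vinyl acetate
Conditions: TBAF (1.1 equiv), AcOH (1.1 equiv), THF, 0 °C
Reagents that add atoms: none
Why: fluoride cleaves the aryl silyl ether rapidly, and buffering with AcOH keeps the medium non-basic so that the enol acetate is not transesterified; the E geometry also prevents intramolecular acyl transfer to the phenol.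

Step 8
Reactants: 11 (E)-2-[2,4-bis(benzyloxy)-6-hydroxyphenyl]vinyl acetate; 12 4-(benzyloxy)benzaldehyde
Product: 14 (E)-2-[2-{acetoxy[4-(benzyloxy)phenyl]methoxy}-4,6-bis(benzyloxy)phenyl]vinyl acetate, via α-chlorobenzyl acetate 13 (not isolated)
Conditions: 12, AcCl (1.0 equiv), ZnCl2 (2 mol%), CH2Cl2, 0 °C; then 11, i-Pr2NEt, −20 °C → rt
Reagents that add atoms: acetyl chloride, CC(Cl)=O
Why: Lewis-acid-catalysed addition of the acyl chloride to the aldehyde gives an α-chloroalkyl ester that O-alkylates the phenol (acyloxyalkylation); the new acetal carbon is racemic, which does not matter because it becomes planar in step 9.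

Step 9
Reactants: 14 (E)-2-[2-{acetoxy[4-(benzyloxy)phenyl]methoxy}-4,6-bis(benzyloxy)phenyl]vinyl acetate; 3 3-O-acetyl-5,7,4′-tri-O-benzyl-(−)-epiafzelechin
Product: 17 3-O-acetyl-5,7,4′-tri-O-benzyl-(−)-epiafzelechin-(4β→8)-3-O-acetyl-5,7,4′-tri-O-benzyl-(−)-epiafzelechin, via O-aryl oxocarbenium ion 15 (not isolated), via 3-acetoxyflavan-4-yl cation 16 (not isolated)
Conditions: 3,3′-bis(2,4,6-triisopropylphenyl)-1,1′-binaphthyl-2,2′-diyl N-triflylphosphoramide (10 mol%, its enantiomer chosen for the drawn configuration), 3 (2 equiv), 4 Å MS, CH2Cl2, slow addition of 14, −60 → −30 °C; Et3N quench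
Reagents that add atoms: none
Why: Proposed new method: the chiral acid ionises the α-acetoxy ether (loss of AcOH) to the (E)-O-aryl oxocarbenium ion 15, C3 of the ortho (E)-enol acetate attacks C2 (a Prins-type cation–olefin closure in which the charge moves to C4, benzylic to ring A and conjugated with O1, O5 and O7, whereas attack through C4 would leave a poorly stabilised α-acyloxy cation), and cation 16 is then captured by C8 of 3 in a Friedel–Crafts step. The closest known reaction types are the segment-coupling Prins cyclisation of α-acetoxy ethers, chiral-anion-controlled additions and Prins cyclisations of oxocarbenium ions under strong chiral Brønsted acids, and the acid-mediated C4–C8 coupling of 3-acyloxyflavan-4-yl cations with flavan-3-ol nucleophiles used for proanthocyanidins; their merger on a styrenyl enol ester is new. Ring C closes in a 6-endo-trig mode with respect to both π bonds, formally a disrotatory 6π closure of the oxatrienyl cation C2=O1–C8a=C4a–C4=C3. C2 and C3 are created together: the aryl group on C2 and the acetoxy group on C3 are the outward substituents of the E,E array and therefore become cis, while the face of 15 that is attacked, hence the absolute (2R,3R) sense, is set by the chiral counter-anion. C4 is set by the 3-acetoxy group, which bridges the α face of 16 as an acetoxonium ion so that the arene enters from the β face (3,4-trans). The step needs ring closure to outrun intermolecular capture of 15 by 3 (secured by the intramolecular six-membered array and the slow addition of 14) and C8 rather than C6 attack of 3 (C8, next to the pyran oxygen, is the more nucleophilic and less hindered site of 5,7-di-O-benzylflavans), and since 3 is enantiopure any stereochemical leakage appears as diastereomers that can be separated.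

Step 10
Reactants: 18 (S)-liquiritigenin
Product: 19 (2S,4S)-2-(4-hydroxyphenyl)chroman-4,7-diol
Conditions: NaBH4, EtOH/THF, 0 °C
Reagents that add atoms: none
Why: borohydride reduction of the flavanone carbonyl should give the 2,4-cis alcohol; the C4 configuration is of no consequence because C4 is ionised in step 12, and C2 is untouched.

Step 11
Reactants: 19 (2S,4S)-2-(4-hydroxyphenyl)chroman-4,7-diol
Product: 20 (2S,4S)-7-(benzyloxy)-2-[4-(benzyloxy)phenyl]chroman-4-ol
Conditions: BnBr (2.1 equiv), K2CO3, DMF, rt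
Reagents that add atoms: benzyl bromide, BrCc1ccccc1
Why: Williamson ether synthesis on the two phenols only; with the ketone already reduced there is no base-induced ring opening to a chalcone, so C2 should keep its configuration.

Step 12
Reactants: 17 3-O-acetyl-5,7,4′-tri-O-benzyl-(−)-epiafzelechin-(4β→8)-3-O-acetyl-5,7,4′-tri-O-benzyl-(−)-epiafzelechin; 20 (2S,4S)-7-(benzyloxy)-2-[4-(benzyloxy)phenyl]chroman-4-ol
Product: 22 (2S)-7,4′-di-O-benzylflavan-(4β→8)-[3-O-acetyl-5,7,4′-tri-O-benzyl-(−)-epiafzelechin]-(4β→8)-[3-O-acetyl-5,7,4′-tri-O-benzyl-(−)-epiafzelechin], via flavan-4-yl cation 21 (not isolated)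
Conditions: TMSOTf (0.2 equiv), 4 Å MS, CH2Cl2, −78 → −40 °C, slow addition of 20; Et3N quench
Reagents that add atoms: none
Why: Friedel–Crafts alkylation by an SN1 path; cation 21 should be attacked by the most nucleophilic free ring A position, C8 of the upper unit of 17 (next to the pyran oxygen, whereas both C6 positions are flanked by two benzyloxy groups), along the axial trajectory anti to the equatorial C2 aryl group, which sets the new C4 as 2,4-trans (4β).

Step 13
Reactants: 22 (2S)-7,4′-di-O-benzylflavan-(4β→8)-[3-O-acetyl-5,7,4′-tri-O-benzyl-(−)-epiafzelechin]-(4β→8)-[3-O-acetyl-5,7,4′-tri-O-benzyl-(−)-epiafzelechin]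
Product: 23 (2S)-7,4′-di-O-benzylflavan-(4β→8)-[5,7,4′-tri-O-benzyl-(−)-epiafzelechin]-(4β→8)-[5,7,4′-tri-O-benzyl-(−)-epiafzelechin]
Conditions: NaOMe (0.3 equiv), MeOH/THF, rt → 40 °C
Reagents that add atoms: none
Why: Zemplén transesterification removes both secondary acetates; benzyl ethers and all stereocentres are inert to methoxide when no free phenol is present.

Step 14
Reactants: 23 (2S)-7,4′-di-O-benzylflavan-(4β→8)-[5,7,4′-tri-O-benzyl-(−)-epiafzelechin]-(4β→8)-[5,7,4′-tri-O-benzyl-(−)-epiafzelechin]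
Product: 24 (2S)-7,4′-dihydroxyflavan-(4β→8)-(−)-epiafzelechin-(4β→8)-(−)-epiafzelechin (CNP0257624.1)
Conditions: H2 (1 atm), Pd(OH)2/C, THF/MeOH/H2O, rt
Reagents that add atoms: none
Why: hydrogenolysis of the eight benzyl ethers; under these mild conditions the cyclic benzylic C2–O bonds and the diarylmethine C4 centres of flavans should survive.

**Compound list**
1 | (−)-epiafzelechin, (2R,3R)-2-(4-hydroxyphenyl)chroman-3,5,7-triol | c1c(O)cc(O)c2c1O[C@H](c1ccc(O)cc1)[C@H](O)C2 | starting material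
2 | 5,7,4′-tri-O-benzyl-(−)-epiafzelechin | c1c(OCc5ccccc5)cc(OCc5ccccc5)c2c1O[C@H](c1ccc(OCc5ccccc5)cc1)[C@H](O)C2 | intermediate
3 | 3-O-acetyl-5,7,4′-tri-O-benzyl-(−)-epiafzelechin | c1c(OCc5ccccc5)cc(OCc5ccccc5)c2c1O[C@H](c1ccc(OCc5ccccc5)cc1)[C@H](OC(C)=O)C2 | intermediate
4 | 2,4,6-trihydroxybenzaldehyde | O=Cc1c(O)cc(O)cc1O | starting material
5 | 2,4-bis(benzyloxy)-6-hydroxybenzaldehyde | O=Cc1c(O)cc(OCc2ccccc2)cc1OCc1ccccc1 | intermediate
6 | 2,4-bis(benzyloxy)-6-(triisopropylsilyloxy)benzaldehyde | O=Cc1c(O[Si](C(C)C)(C(C)C)C(C)C)cc(OCc2ccccc2)cc1OCc1ccccc1 | intermediate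
7 | bis(4,4,5,5-tetramethyl-1,3,2-dioxaborolan-2-yl)methane | CC1(C)OB(CB2OC(C)(C)C(C)(C)O2)OC1(C)C | starting material
8 | lithio-bis(pinacolboryl)methane (not isolated) | [Li]C(B1OC(C)(C)C(C)(C)O1)B1OC(C)(C)C(C)(C)O1 | intermediate
9 | (E)-2-[2,4-bis(benzyloxy)-6-(triisopropylsilyloxy)styryl]-4,4,5,5-tetramethyl-1,3,2-dioxaborolane | CC1(C)OB(/C=C/c2c(O[Si](C(C)C)(C(C)C)C(C)C)cc(OCc3ccccc3)cc2OCc2ccccc2)OC1(C)C | intermediate
10 | (E)-2-[2,4-bis(benzyloxy)-6-(triisopropylsilyloxy)phenyl]vinyl acetate | CC(=O)O/C=C/c1c(O[Si](C(C)C)(C(C)C)C(C)C)cc(OCc2ccccc2)cc1OCc1ccccc1 | intermediate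
11 | (E)-2-[2,4-bis(benzyloxy)-6-hydroxyphenyl]vinyl acetate | CC(=O)O/C=C/c1c(O)cc(OCc2ccccc2)cc1OCc1ccccc1 | intermediate
12 | 4-(benzyloxy)benzaldehyde | O=Cc1ccc(OCc2ccccc2)cc1 | starting material
13 | chloro[4-(benzyloxy)phenyl]methyl acetate, racemic (not isolated) | CC(=O)OC(Cl)c1ccc(OCc2ccccc2)cc1 | intermediate
14 | (E)-2-[2-{acetoxy[4-(benzyloxy)phenyl]methoxy}-4,6-bis(benzyloxy)phenyl]vinyl acetate, racemic at the acetal carbon | CC(=O)O/C=C/c1c(OC(OC(C)=O)c2ccc(OCc3ccccc3)cc2)cc(OCc2ccccc2)cc1OCc1ccccc1 | intermediate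
15 | O-aryl oxocarbenium ion from 14 (not isolated) | CC(=O)O/C=C/c1c([O+]=Cc2ccc(OCc3ccccc3)cc2)cc(OCc2ccccc2)cc1OCc1ccccc1 | intermediate
16 | (2R,3R)-3-acetoxy-5,7-bis(benzyloxy)-2-[4-(benzyloxy)phenyl]chroman-4-yl cation, bridged on its α face by the acetoxy group (not isolated) | c1c(OCc5ccccc5)cc(OCc5ccccc5)c2c1O[C@H](c1ccc(OCc5ccccc5)cc1)[C@H](OC(C)=O)[CH+]2 | intermediate
17 | 3-O-acetyl-5,7,4′-tri-O-benzyl-(−)-epiafzelechin-(4β→8)-3-O-acetyl-5,7,4′-tri-O-benzyl-(−)-epiafzelechin; upper unit (2R,3R,4R) | c1c(OCc5ccccc5)cc(OCc5ccccc5)c2c1O[C@H](c1ccc(OCc5ccccc5)cc1)[C@H](OC(C)=O)[C@H]2c1c(OCc5ccccc5)cc(OCc5ccccc5)c2c1O[C@H](c1ccc(OCc5ccccc5)cc1)[C@H](OC(C)=O)C2 | intermediate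
18 | (S)-liquiritigenin, (2S)-7-hydroxy-2-(4-hydroxyphenyl)chroman-4-one | Oc1ccc([C@@H]2CC(=O)c3ccc(O)cc3O2)cc1 | starting material
19 | (2S,4S)-2-(4-hydroxyphenyl)chroman-4,7-diol | Oc1ccc([C@@H]2C[C@H](O)c3ccc(O)cc3O2)cc1 | intermediate
20 | (2S,4S)-7-(benzyloxy)-2-[4-(benzyloxy)phenyl]chroman-4-ol | O(Cc5ccccc5)c1ccc([C@@H]2C[C@H](O)c3ccc(OCc5ccccc5)cc3O2)cc1 | intermediate
21 | (2S)-7-(benzyloxy)-2-[4-(benzyloxy)phenyl]chroman-4-yl cation (not isolated) | O(Cc5ccccc5)c1ccc([C@@H]2C[CH+]c3ccc(OCc5ccccc5)cc3O2)cc1 | intermediate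
22 | (2S)-7,4′-di-O-benzylflavan-(4β→8)-[3-O-acetyl-5,7,4′-tri-O-benzyl-(−)-epiafzelechin]-(4β→8)-[3-O-acetyl-5,7,4′-tri-O-benzyl-(−)-epiafzelechin] | O(Cc5ccccc5)c1ccc([C@@H]2C[C@@H](c3c(OCc5ccccc5)cc(OCc5ccccc5)c4c3O[C@H](c3ccc(OCc5ccccc5)cc3)[C@H](OC(C)=O)[C@H]4c3c(OCc5ccccc5)cc(OCc5ccccc5)c4c3O[C@H](c3ccc(OCc5ccccc5)cc3)[C@H](OC(C)=O)C4)c3ccc(OCc5ccccc5)cc3O2)cc1 | intermediate
23 | (2S)-7,4′-di-O-benzylflavan-(4β→8)-[5,7,4′-tri-O-benzyl-(−)-epiafzelechin]-(4β→8)-[5,7,4′-tri-O-benzyl-(−)-epiafzelechin] | O(Cc5ccccc5)c1ccc([C@@H]2C[C@@H](c3c(OCc5ccccc5)cc(OCc5ccccc5)c4c3O[C@H](c3ccc(OCc5ccccc5)cc3)[C@H](O)[C@H]4c3c(OCc5ccccc5)cc(OCc5ccccc5)c4c3O[C@H](c3ccc(OCc5ccccc5)cc3)[C@H](O)C4)c3ccc(OCc5ccccc5)cc3O2)cc1 | intermediate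
24 | CNP0257624.1, (2S,4R)-7,4′-dihydroxyflavan-(4β→8)-(2R,3R,4S)-epiafzelechin-(4β→8)-(2R,3R)-epiafzelechin | Oc1ccc([C@@H]2C[C@@H](c3c(O)cc(O)c4c3O[C@H](c3ccc(O)cc3)[C@H](O)[C@H]4c3c(O)cc(O)c4c3O[C@H](c3ccc(O)cc3)[C@H](O)C4)c3ccc(O)cc3O2)cc1 | target

**Step count and risks**
Total step count: 14. Longest linear sequence: 10 steps (steps 3, 4, 5, 6, 7, 8, 9, 12, 13, 14).

Step 9. What may go wrong: the oxocarbenium ion may be intercepted by the external arene, or the enol acetate protonated, before ring closure; the chiral anion may discriminate the two faces poorly; the C4 cation may lose a proton to a flav-3-ene instead of being arylated. The fallback uses known chemistry, sets out from 2 and returns at 17. DDQ oxidation of 2 at C4 in CH2Cl2 containing 2-ethoxyethanol should give 4β-(2-ethoxyethoxy)-5,7,4′-tri-O-benzyl-(−)-epiafzelechin F1. Acetylation (Ac2O, pyridine, DMAP) gives its 3-acetate F2. TMSOTf-catalysed Friedel–Crafts condensation of F2 with an excess of 3 at −78 °C then forms the C4–C8 bond from the β face and gives 17. Here the middle unit is taken from the chiral pool instead of being built.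

Step 12. What may go wrong: the two C6 positions may compete with C8 (poor site selectivity), the 3-unsubstituted cation may be attacked from both faces (2,4-cis epimer), and the product may be alkylated a second time. The fallback changes the order of bond formation, sets out from 20 and from the F2 of the fallback above (itself made from 2), and returns at 22. Exchange of the 4-alkoxy group of F2 for 2,6-dimethylbenzenethiol (BF3·OEt2, CH2Cl2, −78 °C) gives 4β-(2,6-dimethylphenylthio)-3-O-acetyl-5,7,4′-tri-O-benzyl-(−)-epiafzelechin F3, whose C–S bond is inert to hard Lewis acids. Friedel–Crafts coupling of 20 with this single flavan nucleophile (BF3·OEt2, −78 → −40 °C) gives the upper–middle thioether F4, where only C8 and C6 of one unit compete and the 2,4-epimers are separated on a smaller molecule. Thiophilic activation of F4 (N-iodosuccinimide, cat. TfOH, −40 °C) in the presence of 3 then forms the middle–lower C4–C8 bond under control of the 3-acetoxy group and gives 22.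

Step 6. What may go wrong: protodeboronation or oxidative homocoupling of the alkenylboronate may outrun C–O bond formation, and the E geometry may erode. The fallback sets out from 9 and returns at 10. Oxidation of the C–B bond (NaBO3·4H2O, THF/H2O, rt) gives the arylacetaldehyde F5. Enol acetylation (Ac2O, Et3N, DMAP, CH2Cl2) gives 10 together with its Z isomer F6, which is separated and recycled by iodine-catalysed isomerisation.

**Further compounds**
F1 | step 9 | 4β-(2-ethoxyethoxy)-5,7,4′-tri-O-benzyl-(−)-epiafzelechin | c1c(OCc5ccccc5)cc(OCc5ccccc5)c2c1O[C@H](c1ccc(OCc5ccccc5)cc1)[C@H](O)[C@H]2OCCOCC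
F2 | step 9 | 3-O-acetyl-4β-(2-ethoxyethoxy)-5,7,4′-tri-O-benzyl-(−)-epiafzelechin | c1c(OCc5ccccc5)cc(OCc5ccccc5)c2c1O[C@H](c1ccc(OCc5ccccc5)cc1)[C@H](OC(C)=O)[C@H]2OCCOCC
F3 | step 12 | 3-O-acetyl-4β-(2,6-dimethylphenylthio)-5,7,4′-tri-O-benzyl-(−)-epiafzelechin | c1c(OCc5ccccc5)cc(OCc5ccccc5)c2c1O[C@H](c1ccc(OCc5ccccc5)cc1)[C@H](OC(C)=O)[C@H]2Sc1c(C)cccc1C
F4 | step 12 | (2S)-7,4′-di-O-benzylflavan-(4β→8)-[3-O-acetyl-4β-(2,6-dimethylphenylthio)-5,7,4′-tri-O-benzyl-(−)-epiafzelechin] | O(Cc5ccccc5)c1ccc([C@@H]2C[C@@H](c3c(OCc5ccccc5)cc(OCc5ccccc5)c4c3O[C@H](c3ccc(OCc5ccccc5)cc3)[C@H](OC(C)=O)[C@H]4Sc3c(C)cccc3C)c3ccc(OCc5ccccc5)cc3O2)cc1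
F5 | step 6 | 2-[2,4-bis(benzyloxy)-6-(triisopropylsilyloxy)phenyl]acetaldehyde | O=CCc1c(O[Si](C(C)C)(C(C)C)C(C)C)cc(OCc2ccccc2)cc1OCc1ccccc1
F6 | step 6 | (Z)-2-[2,4-bis(benzyloxy)-6-(triisopropylsilyloxy)phenyl]vinyl acetate | CC(=O)O/C=C\c1c(O[Si](C(C)C)(C(C)C)C(C)C)cc(OCc2ccccc2)cc1OCc1ccccc1
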